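**Retrosynthetic overview**
1. The target comes from global hydrogenolysis of its penta-O-benzyl ether. The 3-OH comes from epoxidation and isomerisation of the C2=C3 bond of the matching flavone.
2. Ring C (the pyranone) is the only ring built, and it is formed last. Rings A, B and the benzyl arene (ring D) are bought. The flavone comes from oxidative cyclisation of a 2'-hydroxychalcone through its single free phenol, which lies next to the benzyl group and so fixes C8.
3. The chalcone comes from Claisen–Schmidt condensation of a 3-benzylated ring A acetophenone with 3,4-bis(benzyloxy)benzaldehyde.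
4. Both C–C bonds of the aryl–CH2–aryl bridge come from a new boron-templated three-component ortho-benzylation of a phenol with formaldehyde and 4-(benzyloxy)phenylboronic acid.
5. That phenol comes from selective 4,6-di-O-benzylation of phloroacetophenone.

Assumption: the target SMILES holds no stereocentre and no stereogenic double bond, so the compound is achiral and no enantiocontrol is needed; the only stereo-element on the way is the E-alkene of the chalcone, which is erased on ring closure.

**Step 1**
Reactants: 1 2,4,6-trihydroxyacetophenone (phloroacetophenone)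
Product: 2 1-[4,6-bis(benzyloxy)-2-hydroxyphenyl]ethan-1-one
Conditions: BnBr (2.1 equiv), K2CO3 (2.2 equiv), DMF, 25 to 60 °C
Reagents that add atoms: benzyl bromide, BrCc1ccccc1
Why: Williamson etherification; the 4-OH and one of the two equivalent ortho OH groups are alkylated, after which the last OH is locked in a hydrogen bond to the acetyl C=O and stays free at this stoichiometry.

**Step 2**
Reactants: 2 1-[4,6-bis(benzyloxy)-2-hydroxyphenyl]ethan-1-one; 3 [4-(benzyloxy)phenyl]boronic acid
Product: 6 1-{4,6-bis(benzyloxy)-3-[4-(benzyloxy)benzyl]-2-hydroxyphenyl}ethan-1-one, via 2-aryl-4H-1,3,2-benzodioxaborin 4 (not isolated), via quinone methide borate complex 5 (not isolated)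
Conditions: 3 (1.3 equiv), (CH2O)n (3 equiv), EtCO2H (20 mol%), PhMe, Dean–Stark, 110 °C; then rac-3,3'-dibromo-1,1'-bi-2-naphthol (15 mol%), i-PrOH (3 equiv), 70 °C; H2O work-up
Reagents that add atoms: paraformaldehyde (source of formaldehyde), C=O
Why: Proposed new method: a boron-templated three-component ortho-benzylation in which the arylboronic acid acts first as template and then as aryl donor: 3 esterifies the only free phenol of 2 and delivers formaldehyde through a six-membered transition state to the single open ortho carbon (C3), closing benzodioxaborin 4; the CH2–O bond of 4 sits on a 2,4,6-trioxygenated benzylic carbon and ionises readily once a protic ligand adds to boron (i-PrOH, water or the electron-poor binaphthol, which raises the Lewis acidity of boron), giving the O-bound tetracoordinate borate/ortho-quinone methide pair 5; the electron-rich 4-benzyloxyphenyl group then migrates from boron to the exocyclic CH2 through a closed six-membered transition state driven by rearomatisation, and hydrolysis releases 6, so both C–C bonds of the bridge and the later C8 regiochemistry are set in one flask; converting all of 2 into 4 before the trigger is added suppresses methylene-bridged dimers; the closest known reaction types are the boronic-acid-templated ortho-hydroxymethylation of phenols (Nagata-type, where the aryl group on boron is only a spectator), the Petasis borono-Mannich reaction and the biphenol-catalysed conjugate addition of aryl boronates to preformed ortho-quinone methides, but the merger with formaldehyde and transfer of the template's own aryl group is not known.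

**Step 3**
Reactants: 6 1-{4,6-bis(benzyloxy)-3-[4-(benzyloxy)benzyl]-2-hydroxyphenyl}ethan-1-one; 7 3,4-bis(benzyloxy)benzaldehyde
Product: 8 (E)-1-{4,6-bis(benzyloxy)-3-[4-(benzyloxy)benzyl]-2-hydroxyphenyl}-3-[3,4-bis(benzyloxy)phenyl]prop-2-en-1-one
Conditions: KOH, EtOH/THF (2:1), 40 °C
Reagents that add atoms: none
Why: Claisen–Schmidt aldol condensation of a methyl ketone with a non-enolisable aldehyde; E1cB loss of water gives the thermodynamically preferred E-enone, and the benzyl ethers and the diarylmethane are inert to hydroxide.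

**Step 4**
Reactants: 8 (E)-chalcone
Product: 10 5,7-bis(benzyloxy)-8-[4-(benzyloxy)benzyl]-2-[3,4-bis(benzyloxy)phenyl]-4H-chromen-4-one, via flavanone 9 (not isolated)
Conditions: I2 (10 mol%), DMSO, 130 °C, 2 h
Reagents that add atoms: none
Why: Iodine-catalysed oxidative cyclisation of a 2'-hydroxychalcone (oxa-Michael closure to 9, alpha-iodination and loss of HI, DMSO re-oxidising HI to I2); only the phenol next to the benzyl group is free, so ring C closes on that oxygen and the benzyl group ends at C8.

**Step 5**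
Reactants: 10 penta-O-benzyl flavone
Product: 12 5,7-bis(benzyloxy)-8-[4-(benzyloxy)benzyl]-2-[3,4-bis(benzyloxy)phenyl]-3-hydroxy-4H-chromen-4-one, via flavone 2,3-epoxide 11 (not isolated)
Conditions: DMDO (acetone solution, 3 equiv), CH2Cl2, 0 °C; then p-TsOH·H2O (10 mol%), 25 °C
Reagents that add atoms: dimethyldioxirane (DMDO), CC1(C)OO1
Why: Electrophilic epoxidation of the enol-ether-like C2=C3 bond, followed by acid-catalysed opening of 11 to the C2 oxocarbenium ion and loss of H3 to give the 3-hydroxyflavone; the neutral oxidant leaves the benzyl ethers and the diarylmethane untouched at 0 °C.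

**Step 6**
Reactants: 12 penta-O-benzyl flavonol
Product: 13 8-p-hydroxybenzylquercetin, 2-(3,4-dihydroxyphenyl)-3,5,7-trihydroxy-8-(4-hydroxybenzyl)-4H-chromen-4-one
Conditions: H2 (1 atm), 10% Pd/C, THF/MeOH (1:1), 25 °C
Reagents that add atoms: none
Why: Catalytic hydrogenolysis cleaves the five benzylic C–O bonds, while the C–C bonded diarylmethane and the vinylogous-ester C2=C3 bond of the flavonol are not reduced at 1 atm and room temperature.

**Compound list**
1 | 2,4,6-trihydroxyacetophenone | CC(=O)c1c(O)cc(O)cc1O | starting material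
2 | 1-[4,6-bis(benzyloxy)-2-hydroxyphenyl]ethan-1-one | CC(=O)c1c(O)cc(OCc2ccccc2)cc1OCc1ccccc1 | intermediate
3 | [4-(benzyloxy)phenyl]boronic acid | OB(O)c1ccc(OCc2ccccc2)cc1 | starting material
4 | 1-{5,7-bis(benzyloxy)-2-[4-(benzyloxy)phenyl]-4H-1,3,2-benzodioxaborin-8-yl}ethan-1-one (formed in the flask) | CC(=O)c1c(OCc2ccccc2)cc(OCc2ccccc2)c2c1OB(c1ccc(OCc3ccccc3)cc1)OC2 | intermediate
5 | 2-acetyl-3,5-bis(benzyloxy)-6-methylidenecyclohexa-2,4-dien-1-one bound through its ring C=O oxygen to the boron of 3 as a tetracoordinate borate (formed in the flask) | C=C1C(=[O+][B-](O)(O)c2ccc(OCc3ccccc3)cc2)C(C(C)=O)=C(OCc2ccccc2)C=C1OCc1ccccc1 | intermediate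
6 | 1-{4,6-bis(benzyloxy)-3-[4-(benzyloxy)benzyl]-2-hydroxyphenyl}ethan-1-one | CC(=O)c1c(O)c(Cc2ccc(OCc3ccccc3)cc2)c(OCc2ccccc2)cc1OCc1ccccc1 | intermediate
7 | 3,4-bis(benzyloxy)benzaldehyde | O=Cc1ccc(OCc2ccccc2)c(OCc2ccccc2)c1 | starting material
8 | (E)-1-{4,6-bis(benzyloxy)-3-[4-(benzyloxy)benzyl]-2-hydroxyphenyl}-3-[3,4-bis(benzyloxy)phenyl]prop-2-en-1-one | O=C(/C=C/c1ccc(OCc2ccccc2)c(OCc2ccccc2)c1)c1c(O)c(Cc2ccc(OCc3ccccc3)cc2)c(OCc2ccccc2)cc1OCc1ccccc1 | intermediate
9 | racemic 5,7-bis(benzyloxy)-8-[4-(benzyloxy)benzyl]-2-[3,4-bis(benzyloxy)phenyl]chroman-4-one (formed in the flask) | O=C1CC(c2ccc(OCc3ccccc3)c(OCc3ccccc3)c2)Oc2c(Cc3ccc(OCc4ccccc4)cc3)c(OCc3ccccc3)cc(OCc3ccccc3)c21 | intermediate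
10 | 5,7-bis(benzyloxy)-8-[4-(benzyloxy)benzyl]-2-[3,4-bis(benzyloxy)phenyl]-4H-chromen-4-one | O=c1cc(-c2ccc(OCc3ccccc3)c(OCc3ccccc3)c2)oc2c(Cc3ccc(OCc4ccccc4)cc3)c(OCc3ccccc3)cc(OCc3ccccc3)c12 | intermediate
11 | racemic 2,3-epoxide of 10, cis-fused oxirane across C2–C3 (formed in the flask) | O=C1C2OC2(c2ccc(OCc3ccccc3)c(OCc3ccccc3)c2)Oc2c(Cc3ccc(OCc4ccccc4)cc3)c(OCc3ccccc3)cc(OCc3ccccc3)c21 | intermediate
12 | 5,7-bis(benzyloxy)-8-[4-(benzyloxy)benzyl]-2-[3,4-bis(benzyloxy)phenyl]-3-hydroxy-4H-chromen-4-one | O=c1c(O)c(-c2ccc(OCc3ccccc3)c(OCc3ccccc3)c2)oc2c(Cc3ccc(OCc4ccccc4)cc3)c(OCc3ccccc3)cc(OCc3ccccc3)c12 | intermediate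
13 | 8-p-hydroxybenzylquercetin (achiral) | O=c1c(O)c(-c2ccc(O)c(O)c2)oc2c(Cc3ccc(O)cc3)c(O)cc(O)c12 | target

**Total step count:** 6. **Longest linear sequence:** 6 steps (1 to 13).

**Steps most likely to fail**

Step 2 (the proposed new step). There are four main risks:
- Chelation of boron by the acetyl C=O may slow the templated hydroxymethylation.
- The very electrophilic quinone methide may be caught by a second ring A to give a methylene-bridged dimer.
- The electron-rich boronic acid may protodeboronate.
- The aryl shift from boron may be too slow.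

The fallback uses known chemistry, sets out from 2 and comes back at 6. Electrophilic iodination (NIS, cat. TFA, MeCN, 0 °C) goes ortho to the free phenol and gives 1-[4,6-bis(benzyloxy)-2-hydroxy-3-iodophenyl]ethan-1-one F1. Commercial 4-(benzyloxy)benzyl chloride is turned with Zn dust and LiCl in THF into 4-(benzyloxy)benzylzinc chloride F2. Negishi coupling of the two (Pd(OAc)2, SPhos, THF, 25 °C, slow addition of the zinc reagent, a protocol that tolerates free phenols) then gives 6.

Step 4. At 130 °C the HI formed in the cycle may cleave the 5-O-benzyl ether, and I2/DMSO may oxidise the electron-rich diarylmethane CH2. The fallback replaces chalcone oxidation by a Baker–Venkataraman route, sets out from 6 and comes back at 10, so it bypasses steps 3 and 4. Esterification of the phenol of 6 with commercial 3,4-bis(benzyloxy)benzoic acid (DCC, DMAP, CH2Cl2) gives 2-acetyl-3,5-bis(benzyloxy)-6-[4-(benzyloxy)benzyl]phenyl 3,4-bis(benzyloxy)benzoate F3. Base-induced acyl migration (KOH, pyridine, 50 °C) gives 1-{4,6-bis(benzyloxy)-3-[4-(benzyloxy)benzyl]-2-hydroxyphenyl}-3-[3,4-bis(benzyloxy)phenyl]propane-1,3-dione F4. Cyclodehydration (cat. p-TsOH, PhMe, 80 °C) then gives 10 without any oxidant.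

Step 5. DMDO may react slowly with the hindered, cross-conjugated C2=C3 bond, or may over-oxidise ring A or the benzylic CH2 groups. The fallback swaps electrophilic epoxidation for deprotonation, borylation and oxidation, sets out from 10 and comes back at 12. LDA (THF, −78 °C) removes H3 to give the 3-lithio derivative of 10 F5. B(OMe)3 traps it as dimethyl {5,7-bis(benzyloxy)-8-[4-(benzyloxy)benzyl]-2-[3,4-bis(benzyloxy)phenyl]-4-oxo-4H-chromen-3-yl}boronate F6. AcOH and 30% H2O2 (0 to 25 °C) then oxidise the C–B bond to the 3-OH of 12.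

**Further compounds**
F1 | step 2 | 1-[4,6-bis(benzyloxy)-2-hydroxy-3-iodophenyl]ethan-1-one | CC(=O)c1c(O)c(I)c(OCc2ccccc2)cc1OCc1ccccc1
F2 | step 2 | 4-(benzyloxy)benzylzinc chloride | Cl[Zn]Cc1ccc(OCc2ccccc2)cc1
F3 | step 4 | 2-acetyl-3,5-bis(benzyloxy)-6-[4-(benzyloxy)benzyl]phenyl 3,4-bis(benzyloxy)benzoate | CC(=O)c1c(OC(=O)c2ccc(OCc3ccccc3)c(OCc3ccccc3)c2)c(Cc2ccc(OCc3ccccc3)cc2)c(OCc2ccccc2)cc1OCc1ccccc1
F4 | step 4 | 1-{4,6-bis(benzyloxy)-3-[4-(benzyloxy)benzyl]-2-hydroxyphenyl}-3-[3,4-bis(benzyloxy)phenyl]propane-1,3-dione | O=C(CC(=O)c1ccc(OCc2ccccc2)c(OCc2ccccc2)c1)c1c(O)c(Cc2ccc(OCc3ccccc3)cc2)c(OCc2ccccc2)cc1OCc1ccccc1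
F5 | step 5 | 3-lithio derivative of 10 | [Li]c1c(-c2ccc(OCc3ccccc3)c(OCc3ccccc3)c2)oc2c(Cc3ccc(OCc4ccccc4)cc3)c(OCc3ccccc3)cc(OCc3ccccc3)c2c1=O
F6 | step 5 | dimethyl {5,7-bis(benzyloxy)-8-[4-(benzyloxy)benzyl]-2-[3,4-bis(benzyloxy)phenyl]-4-oxo-4H-chromen-3-yl}boronate | COB(OC)c1c(-c2ccc(OCc3ccccc3)c(OCc3ccccc3)c2)oc2c(Cc3ccc(OCc4ccccc4)cc3)c(OCc3ccccc3)cc(OCc3ccccc3)c2c1=O
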